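## Retrosynthetic overview

1. The target comes from a last-step isomerisation: a one-pot double aromatic Claisen of the 2′-O-(1,1-dimethylallyl)/4′-O-prenyl bis-ether of 2′-hydroxygenistein. The fast tertiary ether fills C3′ as prenyl, so the slow prenyl ether can only reach C5′, where it arrives as reverse-prenyl. These two ethers are also the only ring-B protecting groups.
2. The bis-ether isoflavone comes from an α-formyl-deoxybenzoin, made by 1,2-aroyl shift of a trans-chalcone epoxide. There is no C3–C1′ cross-coupling and no deoxybenzoin acylation.
3. The chalcone comes from a Claisen–Schmidt reaction of tri-O-allyl phloroacetophenone with a doubly etherified 2,4-dihydroxybenzaldehyde. Chelation distinguishes the two OH groups, and the tertiary allyl ether is carried as its alkyne.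
4. Ring order: rings A and B are purchased arenes. Ring C (the pyranone) is the only ring built (step 7), and it closes before ring B is C-alkylated (step 9).

Assumption: the target SMILES has no stereocentre and no stereogenic double bond, so the target is achiral and there is no enantiomer to select. The only stereo-elements are transient (E-enone, racemic trans-epoxide) and are erased in steps 6–7.

## Route

**Step 1**
Reactants: 1, 2,4-dihydroxybenzaldehyde; 2, prenyl bromide (1-bromo-3-methylbut-2-ene)
Product: 3, 2-hydroxy-4-(3-methylbut-2-enyloxy)benzaldehyde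
Conditions: 2 (1.05 equiv), K2CO3 (1.1 equiv), acetone, reflux
Reagents that add atoms: prenyl bromide, CC(C)=CCBr
Why: Williamson etherification; the 2-OH is hydrogen-bonded to the aldehyde while the 4-OH is the more acidic, free phenol, so one equivalent of weak base alkylates O-4 only.

**Step 2**
Reactants: 3; 4, 3-chloro-3-methylbut-1-yne
Product: 5, 2-(2-methylbut-3-yn-2-yloxy)-4-(3-methylbut-2-enyloxy)benzaldehyde
Conditions: 4 (2 equiv), DBU (2.2 equiv), CuCl2·2H2O (1 mol %), MeCN, 0 °C → rt
Reagents that add atoms: 3-chloro-3-methylbut-1-yne, C#CC(C)(C)Cl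
Why: Copper-catalysed propargylic etherification; DBU breaks the chelate, the Cu-acetylide-derived electrophile is slim and takes acidic phenoxides well, and the alkyne is an acid-, BF3- and Pd(0)-tolerant mask for the fragile 1,1-dimethylallyl ether.

**Step 3**
Reactants: 6, 2′,4′,6′-trihydroxyacetophenone; 7, allyl bromide
Product: 8, 1-[2,4,6-tris(allyloxy)phenyl]ethanone
Conditions: 7 (4 equiv), K2CO3 (5 equiv), DMF, 60 °C
Reagents that add atoms: allyl bromide, C=CCBr
Why: Exhaustive Williamson O-allylation; allyl ethers survive KOH, HOO⁻ and BF3 (behaving like the classical benzyl ethers in this chemistry) and are later removed by Pd(0) without acid.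

**Step 4**
Reactants: 5; 8
Product: 9, (E)-3-[2-(2-methylbut-3-yn-2-yloxy)-4-(3-methylbut-2-enyloxy)phenyl]-1-[2,4,6-tris(allyloxy)phenyl]prop-2-en-1-one
Conditions: 50% aq KOH, EtOH, rt, 36 h
Reagents that add atoms: none
Why: Claisen–Schmidt condensation; only the ketone is enolisable, every ether is base-stable, and E1cB dehydration gives the thermodynamic E-enone.

**Step 5**
Reactants: 9
Product: 10, (±)-trans-{3-[2-(2-methylbut-3-yn-2-yloxy)-4-(3-methylbut-2-enyloxy)phenyl]oxiran-2-yl}[2,4,6-tris(allyloxy)phenyl]methanone
Conditions: 30% H2O2, 2 M NaOH, MeOH–THF, 0 °C → rt; used crude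
Reagents that add atoms: hydrogen peroxide, OO
Why: Weitz–Scheffer nucleophilic epoxidation; HOO⁻ adds only to the electron-poor enone, leaving the four isolated alkenes and the alkyne untouched, and stepwise addition/closure from the E-enone gives the racemic trans-epoxide, whose two stereocentres are erased later.

**Step 6**
Reactants: 10
Product: 11, 2-[2-(2-methylbut-3-yn-2-yloxy)-4-(3-methylbut-2-enyloxy)phenyl]-3-oxo-3-[2,4,6-tris(allyloxy)phenyl]propanal (mainly its chelated enol; C2 is configurationally labile)
Conditions: BF3·OEt2 (0.5 equiv), CH2Cl2, −40 → −10 °C, 15 min; sat. NaHCO3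
Reagents that add atoms: none
Why: House–Meinwald-type rearrangement of an α,β-epoxy ketone; the C–O bond benzylic to the 2,4-dialkoxyaryl ring ionises, the aroyl group shifts 1,2 to that carbon to give the isoflavone connectivity, and the strong donor ring allows conditions cold and brief enough for the ethers.

**Step 7**
Reactants: 11
Product: 12, 5,7-dihydroxy-3-[2-(2-methylbut-3-yn-2-yloxy)-4-(3-methylbut-2-enyloxy)phenyl]-4H-chromen-4-one
Conditions: Pd(PPh3)4 (5 mol %), morpholine (10 equiv), THF, rt → 45 °C; then AcOH, rt
Reagents that add atoms: none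
Why: Tsuji–Trost deallylation; unsubstituted allyl ethers of the acidic ring-A phenols ionise much faster than the prenyl or propargyl ethers, morpholine traps the allyl groups and temporarily turns the formyl group into an enaminone (blocking C-allylation), and the freed ortho-phenol closes ring C by addition–elimination while both ring-B oxygens stay masked, so no benzofuran can form.

**Step 8**
Reactants: 12
Product: 13, 5,7-dihydroxy-3-[2-(2-methylbut-3-en-2-yloxy)-4-(3-methylbut-2-enyloxy)phenyl]-4H-chromen-4-one
Conditions: H2 (1 atm), Lindlar catalyst, quinoline, EtOAc, rt, stopped at 1 equiv H2; kept below 30 °C and used directly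
Reagents that add atoms: none (H2 only)
Why: Lindlar semihydrogenation; the terminal alkyne outcompetes the trisubstituted prenyl alkene and the conjugated chromone C2=C3 for the poisoned Pd surface.

**Step 9 (key step)**
Reactants: 13
Product: 14, 3-[2,4-dihydroxy-5-(2-methylbut-3-en-2-yl)-3-(3-methylbut-2-enyl)phenyl]-5,7-dihydroxy-4H-chromen-4-one
Conditions: BSA (8 equiv), PhNEt2, 115 °C, 1.5 h, then 200 °C (sealed tube/µW), 45–60 min; MeOH/aq citric acid work-up
Reagents that add atoms: none (TMS groups from BSA are lost on work-up)
Why: Proposed new method: two known [3,3] aromatic Claisen rearrangements are run as one rate-programmed cascade on an otherwise unprotected isoflavone; the tertiary ether rearranges first (roughly 100-fold faster than a prenyl ether) and, with C1′ blocked, can only deliver a 3-methylbut-2-enyl group (allyl inversion) to C3′; the 4′-O-prenyl ether then has one open ortho carbon and at 200 °C delivers the 2-methylbut-3-en-2-yl group (again by inversion) to C5′, attack at the now substituted C3′ being reversible and congested; BSA silylates each phenol as it forms to suppress abnormal Claisen and chroman/dihydrofuran formation; the closest known reaction types are the low-temperature Claisen of aryl 1,1-dimethylallyl ethers to o-prenylphenols and the high-temperature Claisen of aryl prenyl ethers to o-(1,1-dimethylallyl)phenols; no stereocentre is created.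

## Compound list

| No. | Name | SMILES | Role |
|---|---|---|---|
| 1 | 2,4-dihydroxybenzaldehyde | O=Cc1ccc(O)cc1O | starting material |
| 2 | prenyl bromide | CC(C)=CCBr | starting material |
| 3 | 2-hydroxy-4-(prenyloxy)benzaldehyde | O=Cc1ccc(OCC=C(C)C)cc1O | intermediate |
| 4 | 3-chloro-3-methylbut-1-yne | C#CC(C)(C)Cl | starting material |
| 5 | 2-(2-methylbut-3-yn-2-yloxy)-4-(prenyloxy)benzaldehyde | O=Cc1ccc(OCC=C(C)C)cc1OC(C)(C)C#C | intermediate |
| 6 | 2′,4′,6′-trihydroxyacetophenone | CC(=O)c1c(O)cc(O)cc1O | starting material |
| 7 | allyl bromide | C=CCBr | starting material |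
| 8 | 2,4,6-tris(allyloxy)acetophenone | CC(=O)c1c(OCC=C)cc(OCC=C)cc1OCC=C | intermediate |
| 9 | (E)-chalcone | O=C(/C=C/c1ccc(OCC=C(C)C)cc1OC(C)(C)C#C)c1c(OCC=C)cc(OCC=C)cc1OCC=C | intermediate |
| 10 | trans-chalcone epoxide, racemic ((2S,3R) enantiomer drawn) | O=C(c1c(OCC=C)cc(OCC=C)cc1OCC=C)[C@H]1O[C@@H]1c1ccc(OCC=C(C)C)cc1OC(C)(C)C#C | intermediate |
| 11 | α-formyl-deoxybenzoin (enolised, no fixed stereocentre) | O=CC(C(=O)c1c(OCC=C)cc(OCC=C)cc1OCC=C)c1ccc(OCC=C(C)C)cc1OC(C)(C)C#C | intermediate |
| 12 | 5,7-dihydroxy-2′-(1,1-dimethylpropargyloxy)-4′-(prenyloxy)isoflavone | O=c1c(-c2ccc(OCC=C(C)C)cc2OC(C)(C)C#C)coc2cc(O)cc(O)c12 | intermediate |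
| 13 | 5,7-dihydroxy-2′-(1,1-dimethylallyloxy)-4′-(prenyloxy)isoflavone | O=c1c(-c2ccc(OCC=C(C)C)cc2OC(C)(C)C=C)coc2cc(O)cc(O)c12 | intermediate |
| 14 | 3-[2,4-dihydroxy-5-(2-methylbut-3-en-2-yl)-3-(3-methylbut-2-enyl)phenyl]-5,7-dihydroxy-4H-chromen-4-one (achiral) | C=CC(C)(C)c1cc(-c2coc3cc(O)cc(O)c3c2=O)c(O)c(CC=C(C)C)c1O | target |

## Step count and risks

Total steps: 9.
Longest linear sequence: 8 (steps 1, 2, 4, 5, 6, 7, 8, 9).

Three steps most likely to fail:

1. **Step 9, double Claisen.** Possible problems are abnormal Claisen, loss of isoprene or prenyl, and C3′/C5′ scrambling.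
   - Fallback: build ring B before ring C. On 2,4-dihydroxybenzaldehyde run two separate Claisens, both from O-4.
   - First, the 4-O-(1,1-dimethylallyl) ether gives C3-prenyl, directed to C3 by chelate-induced bond fixation. Then the 4-O-prenyl ether gives C5 reverse-prenyl, with anhydride trapping.
   - Mask both phenols as MOM ethers and take this aldehyde through steps 4–7. Ring A remains allyl-protected, so ring C still closes first. Finish with mild acid.
2. **Step 6, aroyl shift.** Possible problems are loss of prenyl cation from the para-alkoxy-stabilised cation, and fluorohydrin or 1,2-diketone formation.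
   - Fallback: abandon the rearrangement and form C3–C1′ under basic conditions by Suzuki coupling.
   - The partners are 3-iodo-5,7-bis(allyloxy)chromone and the pinacol boronate of 1-bromo-2-(2-methylbut-3-yn-2-yloxy)-4-(prenyloxy)benzene.
   - After Pd(0) deallylation the route rejoins at compound 12.
3. **Step 2, tertiary etherification of the chelated, hindered 2-OH.**
   - Fallback: reverse the polarity and use SNAr of potassium 2-methylbut-3-yn-2-olate on 2-fluoro-4-(prenyloxy)benzaldehyde, activated by the ortho-formyl group.
   - The phenol then never has to act as the nucleophile.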